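**Retrosynthetic overview**
- Last bond: the O8 methacrylate, put on the 8β-hydroxyl of the finished epoxy germacranolide.
- Key disconnection: C7–C8 and O6–C12 in one operation. An acyclic (Z)-2-(bromomethyl)-4-hydroxy-2-enoate carrying a C8 aldehyde closes the ten-membered carbocycle by indium Barbier allylation and then the γ-lactone on O6, setting C7 and C8.
- C6 carbinol and C7/C11/C12/C13: asymmetric addition of methyl propiolate to the (Z)-enal, trans-hydroalumination/iodination, hydroxymethyl Stille coupling.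
- Oxirane: Sharpless epoxidation of the C14 allylic alcohol, whose trisubstituted alkene comes from a β-oxido ylide olefination joining a nerol-derived C1 aldehyde, a C8–C10 ylide and formaldehyde (C14).
- Ring order: oxirane first (step 5), then carbocycle and lactone together (step 12).

Assumption: germacrane numbering (C1–C15) is used for atom labels, and the (S,S)-ProPhenol antipode is taken to give the 6R carbinol (otherwise its enantiomer is used).

**Step 1**
Reactants: 1 nerol [(2Z)-3,7-dimethylocta-2,6-dien-1-ol]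
Product: 2 tert-butyl{[(2Z)-3,7-dimethylocta-2,6-dien-1-yl]oxy}dimethylsilane
Conditions: TBSCl, imidazole, CH2Cl2, 0 °C to rt
Reagents that add atoms: tert-butyldimethylsilyl chloride, CC(C)(C)[Si](C)(C)Cl
Why: Standard silyl ether formation (Corey TBSCl/imidazole protocol) masks the C6 oxygen for the organolithium and titanium steps without touching the Z alkene or creating a stereocentre.

**Step 2**
Reactants: 2 tert-butyl{[(2Z)-3,7-dimethylocta-2,6-dien-1-yl]oxy}dimethylsilane
Product: 4 (4Z)-6-[(tert-butyldimethylsilyl)oxy]-4-methylhex-4-enal, via ozonide 3 (not isolated)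
Conditions: O3 (1.0 equiv, Sudan Red 7B end point), pyridine (cat), CH2Cl2, −78 °C; then Me2S, −78 °C to rt
Reagents that add atoms: ozone, [O-][O+]=O
Why: Regioselective ozonolysis (Criegee mechanism, reductive work-up) cleaves the electron-richer isopropylidene alkene in preference to the alkene deactivated by the allylic silyloxy group, giving the C1 aldehyde and acetone with the Z-configured C4=C5 bond intact.

**Step 3**
Reactants: 5 (3-bromopropoxy)(tert-butyl)dimethylsilane
Product: 6 {3-[(tert-butyldimethylsilyl)oxy]propyl}triphenylphosphonium bromide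
Conditions: PPh3, K2CO3 (cat), MeCN, 80 °C
Reagents that add atoms: triphenylphosphine, c1ccc(cc1)P(c1ccccc1)c1ccccc1
Why: SN2 quaternisation of triphenylphosphine by the primary bromide gives the Wittig salt that carries C10, C9 and C8.

**Step 4**
Reactants: 6 {3-[(tert-butyldimethylsilyl)oxy]propyl}triphenylphosphonium bromide; 4 (4Z)-6-[(tert-butyldimethylsilyl)oxy]-4-methylhex-4-enal
Product: 10 (2Z,6Z)-8-[(tert-butyldimethylsilyl)oxy]-2-{2-[(tert-butyldimethylsilyl)oxy]ethyl}-6-methylocta-2,6-dien-1-ol, via ylide 7 (not isolated), via lithium betaine 8 (not isolated), via oxido ylide 9 (not isolated)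
Conditions: PhLi (1 equiv), THF/Et2O, −78 °C; add 4, −78 °C; PhLi (1 equiv), −78 to −30 °C; (CH2O)n, −30 °C to rt; then H2O
Reagents that add atoms: formaldehyde (from paraformaldehyde), C=O
Why: Corey–Schlosser β-oxido ylide olefination (SCOOPY variant of the Wittig reaction) hydroxymethylates the deprotonated lithium betaine at the position a proton takes in the Schlosser modification, so loss of Ph3PO gives the trisubstituted alkene with C14 cis to C2 and C9 trans to C2, the geometry that later becomes the trans 1,10-epoxide.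

**Step 5**
Reactants: 10 (2Z,6Z)-8-[(tert-butyldimethylsilyl)oxy]-2-{2-[(tert-butyldimethylsilyl)oxy]ethyl}-6-methylocta-2,6-dien-1-ol
Product: 12 [(2S,3R)-2-{2-[(tert-butyldimethylsilyl)oxy]ethyl}-3-{(3Z)-5-[(tert-butyldimethylsilyl)oxy]-3-methylpent-3-en-1-yl}oxiran-2-yl]methyl acetate, via epoxy alcohol 11 (not isolated)
Conditions: Ti(OiPr)4 (10 mol%), L-(+)-diethyl tartrate (12 mol%), t-BuOOH, 4 Å MS, CH2Cl2, −20 °C; then Ac2O, Et3N, DMAP (cat), −20 to 0 °C
Reagents that add atoms: tert-butyl hydroperoxide, CC(C)(C)OO; acetic anhydride, CC(=O)OC(C)=O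
Why: Katsuki–Sharpless asymmetric epoxidation with the natural tartrate delivers oxygen to the face of the allylic alcohol that gives the (2S,3R)-epoxy alcohol (same sense as nerol to (2S,3R)-2,3-epoxynerol), which is C1 R and C10 S, while the other alkene has no free allylic hydroxyl and stays inert, and in situ acetylation installs the C14 acetate.

**Step 6**
Reactants: 12 [(2S,3R)-2-{2-[(tert-butyldimethylsilyl)oxy]ethyl}-3-{(3Z)-5-[(tert-butyldimethylsilyl)oxy]-3-methylpent-3-en-1-yl}oxiran-2-yl]methyl acetate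
Product: 13 [(2S,3R)-2-(2-hydroxyethyl)-3-[(3Z)-5-hydroxy-3-methylpent-3-en-1-yl]oxiran-2-yl]methyl acetate
Conditions: Bu4NF, AcOH, THF, 0 °C to rt
Reagents that add atoms: none
Why: Fluoride-driven desilylation, buffered with acetic acid so that the acetate and the epoxide survive, frees both primary alcohols at once.

**Step 7**
Reactants: 13 [(2S,3R)-2-(2-hydroxyethyl)-3-[(3Z)-5-hydroxy-3-methylpent-3-en-1-yl]oxiran-2-yl]methyl acetate
Product: 14 [(2S,3R)-2-(2-hydroxyethyl)-3-[(3Z)-3-methyl-5-oxopent-3-en-1-yl]oxiran-2-yl]methyl acetate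
Conditions: MnO2 (activated, excess), CH2Cl2, rt
Reagents that add atoms: none
Why: Chemoselective allylic oxidation with MnO2 converts only the allylic C6 alcohol into the Z-enal under neutral conditions that leave the saturated C8 alcohol, the epoxide and the alkene geometry unchanged.

**Step 8**
Reactants: 14 [(2S,3R)-2-(2-hydroxyethyl)-3-[(3Z)-3-methyl-5-oxopent-3-en-1-yl]oxiran-2-yl]methyl acetate; 15 methyl propiolate
Product: 17 methyl (4R,5Z)-8-[(2R,3S)-3-(acetoxymethyl)-3-(2-hydroxyethyl)oxiran-2-yl]-4-hydroxy-6-methyloct-5-en-2-ynoate, via zinc acetylide 16 (not isolated)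
Conditions: Me2Zn (4 equiv), (S,S)-ProPhenol (20 mol%), Ph3PO (40 mol%), PhMe, 4 °C; aq NH4Cl
Reagents that add atoms: none
Why: Trost ProPhenol/Me2Zn asymmetric alkynylation, in which the dinuclear zinc catalyst binds the enal and delivers the zinc acetylide to one carbonyl face, sets the C6 carbinol as R while the free C8 hydroxyl is only deprotonated.

**Step 9**
Reactants: 17 methyl (4R,5Z)-8-[(2R,3S)-3-(acetoxymethyl)-3-(2-hydroxyethyl)oxiran-2-yl]-4-hydroxy-6-methyloct-5-en-2-ynoate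
Product: 19 methyl (2Z,4R,5Z)-8-[(2R,3S)-3-(acetoxymethyl)-3-(2-hydroxyethyl)oxiran-2-yl]-4-hydroxy-2-iodo-6-methylocta-2,5-dienoate, via vinylalanate 18 (not isolated)
Conditions: NaAlH2(OCH2CH2OMe)2 (2.5 equiv), THF, −72 °C, 30 min; then I2, −78 °C; H2O
Reagents that add atoms: iodine, II
Why: Hydroxyl-directed trans-hydroalumination of the γ-hydroxy ynoate (hydride passes from the C6 alkoxyaluminate to C7 and aluminium ends on C11 in a five-membered ring) followed by iododealumination with retention gives the 2-iodo enoate with C6 cis to iodine and trans to the ester, so it cannot lactonise.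

**Step 10**
Reactants: 19 methyl (2Z,4R,5Z)-8-[(2R,3S)-3-(acetoxymethyl)-3-(2-hydroxyethyl)oxiran-2-yl]-4-hydroxy-2-iodo-6-methylocta-2,5-dienoate
Product: 20 methyl (2Z,4R,5Z)-8-[(2R,3S)-3-(acetoxymethyl)-3-(2-oxoethyl)oxiran-2-yl]-4-hydroxy-2-iodo-6-methylocta-2,5-dienoate
Conditions: TEMPO (10 mol%), PhI(OAc)2, CH2Cl2, rt
Reagents that add atoms: none
Why: Oxoammonium (TEMPO/PhI(OAc)2) oxidation is selective for the unhindered primary alcohol over the hindered secondary allylic alcohol and stops at the aldehyde under non-basic conditions that the β,γ-epoxy aldehyde tolerates.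

**Step 11**
Reactants: 20 methyl (2Z,4R,5Z)-8-[(2R,3S)-3-(acetoxymethyl)-3-(2-oxoethyl)oxiran-2-yl]-4-hydroxy-2-iodo-6-methylocta-2,5-dienoate
Product: 21 methyl (2E,4R,5Z)-8-[(2R,3S)-3-(acetoxymethyl)-3-(2-oxoethyl)oxiran-2-yl]-4-hydroxy-2-(hydroxymethyl)-6-methylocta-2,5-dienoate
Conditions: Bu3SnCH2OH, Pd2(dba)3 (5 mol%), AsPh3, CuI (cat), NMP, 45 °C
Reagents that add atoms: (tributylstannyl)methanol, CCCC[Sn](CCCC)(CCCC)CO
Why: Stille cross-coupling transfers the hydroxymethyl group to the alkenyl iodide with retention of geometry, placing C13 cis to C6.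

**Step 12**
Reactants: 21 methyl (2E,4R,5Z)-8-[(2R,3S)-3-(acetoxymethyl)-3-(2-oxoethyl)oxiran-2-yl]-4-hydroxy-2-(hydroxymethyl)-6-methylocta-2,5-dienoate
Product: 25 (1R,4Z,6R,7R,8R,10S)-14-acetoxy-1,10-epoxy-8-hydroxygermacra-4,11(13)-dien-12,6-olide, via allylic bromide 22 (not isolated), via allylindium species 23 (not isolated), via dihydroxy ester 24 (not isolated)
Conditions: PPh3, NBS, CH2Cl2, −30 °C; crude bromide, In powder (3 equiv), THF/H2O 1:1 (0.002 M), rt; then 2-hydroxypyridine (cat), PhMe, 50 °C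
Reagents that add atoms: none
Why: Proposed new method: Appel-type bromination of the primary allylic alcohol and indium insertion give a Z-configured 2-(methoxycarbonyl)allylindium chelated by the free C6 hydroxyl, which adds to the C8 aldehyde through a chair Zimmerman–Traxler transition state so that the C7–C8 bond closes the ten-membered ring with C8 entering anti to the C5 alkenyl group (C7 R, trans to O6) and with the syn C7/C8 relationship fixed by the Z allyl geometry (C8 R), after which the 6α-hydroxyl rather than the 8β-hydroxyl (which could only give a strained cis-fused lactone) closes the trans γ-lactone with loss of methanol; the closest known reactions are chromium-, zinc- and indium-mediated macrocyclising Barbier or Nozaki–Hiyama allylation–lactonisations of 2-(bromomethyl)acrylates at C6–C7 and hydroxyl-chelated indium allylations in water.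

**Step 13**
Reactants: 25 (1R,4Z,6R,7R,8R,10S)-14-acetoxy-1,10-epoxy-8-hydroxygermacra-4,11(13)-dien-12,6-olide
Product: 26 (1R,4Z,6R,7R,8R,10S)-14-acetoxy-1,10-epoxy-8-(methacryloyloxy)germacra-4,11(13)-dien-12,6-olide (CNP0150481.2)
Conditions: methacrylic anhydride, Et3N, DMAP (cat), CH2Cl2, 0 °C to rt
Reagents that add atoms: methacrylic anhydride, CC(=C)C(=O)OC(=O)C(C)=C
Why: DMAP-catalysed acyl transfer esterifies the only free hydroxyl with retention at C8 and completes the target.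

**Compound list**
1 | nerol, (2Z)-3,7-dimethylocta-2,6-dien-1-ol | CC(C)=CCC/C(C)=C\CO | starting material
2 | tert-butyl{[(2Z)-3,7-dimethylocta-2,6-dien-1-yl]oxy}dimethylsilane | CC(C)=CCC/C(C)=C\CO[Si](C)(C)C(C)(C)C | intermediate
3 | ozonide, 3-{(3Z)-5-[(tert-butyldimethylsilyl)oxy]-3-methylpent-3-en-1-yl}-5,5-dimethyl-1,2,4-trioxolane (racemic at C3) | CC1(C)OOC(CC/C(C)=C\CO[Si](C)(C)C(C)(C)C)O1 | intermediate
4 | (4Z)-6-[(tert-butyldimethylsilyl)oxy]-4-methylhex-4-enal | O=CCC/C(C)=C\CO[Si](C)(C)C(C)(C)C | intermediate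
5 | (3-bromopropoxy)(tert-butyl)dimethylsilane | BrCCCO[Si](C)(C)C(C)(C)C | starting material
6 | {3-[(tert-butyldimethylsilyl)oxy]propyl}triphenylphosphonium bromide | CC(C)(C)[Si](C)(C)OCCC[P+](c1ccccc1)(c1ccccc1)c1ccccc1.[Br-] | intermediate
7 | ylide, {3-[(tert-butyldimethylsilyl)oxy]propylidene}triphenylphosphorane | CC(C)(C)[Si](C)(C)OCCC=P(c1ccccc1)(c1ccccc1)c1ccccc1 | intermediate
8 | lithium betaine from 7 and 4 (O-lithio β-oxido phosphonium bromide, diastereomer mixture) | [Li]OC(CC/C(C)=C\CO[Si](C)(C)C(C)(C)C)C(CCO[Si](C)(C)C(C)(C)C)[P+](c1ccccc1)(c1ccccc1)c1ccccc1.[Br-] | intermediate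
9 | β-oxido ylide (O-lithio, carbinol centre unassigned) | [Li]OC(CC/C(C)=C\CO[Si](C)(C)C(C)(C)C)C(CCO[Si](C)(C)C(C)(C)C)=P(c1ccccc1)(c1ccccc1)c1ccccc1 | intermediate
10 | (2Z,6Z)-8-[(tert-butyldimethylsilyl)oxy]-2-{2-[(tert-butyldimethylsilyl)oxy]ethyl}-6-methylocta-2,6-dien-1-ol | OC/C(CCO[Si](C)(C)C(C)(C)C)=C\CC/C(C)=C\CO[Si](C)(C)C(C)(C)C | intermediate
11 | [(2S,3R)-2-{2-[(tert-butyldimethylsilyl)oxy]ethyl}-3-{(3Z)-5-[(tert-butyldimethylsilyl)oxy]-3-methylpent-3-en-1-yl}oxiran-2-yl]methanol | CC(C)(C)[Si](C)(C)OCC[C@@]1(CO)O[C@@H]1CC/C(C)=C\CO[Si](C)(C)C(C)(C)C | intermediate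
12 | [(2S,3R)-2-{2-[(tert-butyldimethylsilyl)oxy]ethyl}-3-{(3Z)-5-[(tert-butyldimethylsilyl)oxy]-3-methylpent-3-en-1-yl}oxiran-2-yl]methyl acetate | CC(C)(C)[Si](C)(C)OCC[C@@]1(COC(C)=O)O[C@@H]1CC/C(C)=C\CO[Si](C)(C)C(C)(C)C | intermediate
13 | [(2S,3R)-2-(2-hydroxyethyl)-3-[(3Z)-5-hydroxy-3-methylpent-3-en-1-yl]oxiran-2-yl]methyl acetate | OCC[C@@]1(COC(C)=O)O[C@@H]1CC/C(C)=C\CO | intermediate
14 | [(2S,3R)-2-(2-hydroxyethyl)-3-[(3Z)-3-methyl-5-oxopent-3-en-1-yl]oxiran-2-yl]methyl acetate | OCC[C@@]1(COC(C)=O)O[C@@H]1CC/C(C)=C\C=O | intermediate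
15 | methyl propiolate (methyl prop-2-ynoate) | C#CC(=O)OC | starting material
16 | zinc acetylide, methyl 3-(methylzincio)prop-2-ynoate | C[Zn]C#CC(=O)OC | intermediate
17 | methyl (4R,5Z)-8-[(2R,3S)-3-(acetoxymethyl)-3-(2-hydroxyethyl)oxiran-2-yl]-4-hydroxy-6-methyloct-5-en-2-ynoate | OCC[C@@]1(COC(C)=O)O[C@@H]1CC/C(C)=C\[C@@H](O)C#CC(=O)OC | intermediate
18 | vinylalanate: disodium salt in which O6 and C11 are bridged by Al(OCH2CH2OMe)2 (five-membered ring) and O8 carries AlH(OCH2CH2OMe)2 | [Na+].[Na+].COCCO[AlH-](OCCOC)OCC[C@@]1(COC(C)=O)O[C@@H]1CC/C(C)=C\[C@H]1O[Al-](OCCOC)(OCCOC)C(C(=O)OC)=C1 | intermediate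
19 | methyl (2Z,4R,5Z)-8-[(2R,3S)-3-(acetoxymethyl)-3-(2-hydroxyethyl)oxiran-2-yl]-4-hydroxy-2-iodo-6-methylocta-2,5-dienoate | OCC[C@@]1(COC(C)=O)O[C@@H]1CC/C(C)=C\[C@@H](O)/C=C(\I)C(=O)OC | intermediate
20 | methyl (2Z,4R,5Z)-8-[(2R,3S)-3-(acetoxymethyl)-3-(2-oxoethyl)oxiran-2-yl]-4-hydroxy-2-iodo-6-methylocta-2,5-dienoate | O=CC[C@@]1(COC(C)=O)O[C@@H]1CC/C(C)=C\[C@@H](O)/C=C(\I)C(=O)OC | intermediate
21 | methyl (2E,4R,5Z)-8-[(2R,3S)-3-(acetoxymethyl)-3-(2-oxoethyl)oxiran-2-yl]-4-hydroxy-2-(hydroxymethyl)-6-methylocta-2,5-dienoate | O=CC[C@@]1(COC(C)=O)O[C@@H]1CC/C(C)=C\[C@@H](O)/C=C(\CO)C(=O)OC | intermediate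
22 | methyl (2Z,4R,5Z)-8-[(2R,3S)-3-(acetoxymethyl)-3-(2-oxoethyl)oxiran-2-yl]-2-(bromomethyl)-4-hydroxy-6-methylocta-2,5-dienoate | O=CC[C@@]1(COC(C)=O)O[C@@H]1CC/C(C)=C\[C@@H](O)/C=C(\CBr)C(=O)OC | intermediate
23 | allylindium species from 22 (drawn as the C13 dibromoindium compound of the sesquibromide mixture) | O=CC[C@@]1(COC(C)=O)O[C@@H]1CC/C(C)=C\[C@@H](O)/C=C(\C[In](Br)Br)C(=O)OC | intermediate
24 | methyl (1R,4Z,6R,7R,8R,10S)-14-acetoxy-1,10-epoxy-6,8-dihydroxygermacra-4,11(13)-dien-12-oate | O[C@@H]1C[C@@]2(COC(C)=O)O[C@@H]2CC/C(C)=C\[C@@H](O)[C@@H]1C(=C)C(=O)OC | intermediate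
25 | (1R,4Z,6R,7R,8R,10S)-14-acetoxy-1,10-epoxy-8-hydroxygermacra-4,11(13)-dien-12,6-olide | O[C@@H]1C[C@@]2(COC(C)=O)O[C@@H]2CC/C(C)=C\[C@H]2OC(=O)C(=C)[C@@H]21 | intermediate
26 | (1R,4Z,6R,7R,8R,10S)-14-acetoxy-1,10-epoxy-8-(methacryloyloxy)germacra-4,11(13)-dien-12,6-olide | C=C(C)C(=O)O[C@@H]1C[C@@]2(COC(C)=O)O[C@@H]2CC/C(C)=C\[C@H]2OC(=O)C(=C)[C@@H]21 | target

**Step count**
Total: 13 steps. Longest linear sequence: 12 (steps 1, 2 and 4–13; step 3 is a one-step branch).

**Three steps most likely to fail, each with one fallback**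

Step 12 (ring closure and lactonisation): the free γ-hydroxy allylic bromide may cyclise to a dihydrofuran, the ten-membered closure may lose to oligomerisation, or the 8,12-lactone may compete. The fallback sets out from 19 and returns at 25. Coupling of 19 with bis(pinacolatoboryl)methane (Pd[P(t-Bu)3]2, K3PO4, aq THF, rt) gives the allylboronate diol F1. TEMPO/PhI(OAc)2 oxidation then gives the allylboronate aldehyde F2. On warming in toluene F2 closes the ring by intramolecular allylboration (boron-centred chair, same Z allyl geometry, same syn C7/C8 outcome) and lactonises on aqueous work-up.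

Step 4 (β-oxido ylide hydroxymethylation): betaine deprotonation or formaldehyde capture may be inefficient. The fallback sets out from 4 and returns at 10. Alkylation of commercial methyl bis(2,2,2-trifluoroethyl)phosphonoacetate with (2-iodoethoxy)(tert-butyl)dimethylsilane (NaH, DMSO) gives the substituted Still–Gennari phosphonate F3. Olefination of 4 with F3 (KN(SiMe3)2, 18-crown-6, THF, −78 °C) gives the Z-enoate F4, and i-Bu2AlH (CH2Cl2, −78 °C) reduces F4 to 10.

Step 11 (hydroxymethyl Stille coupling on the epoxy aldehyde): the β,γ-epoxy aldehyde may not survive warm coupling conditions. The fallback sets out from 20 and returns at 25. Room-temperature Negishi coupling of 20 with PivOCH2ZnI (Pd(PPh3)4 cat, THF) gives the allylic pivalate F5. F5 is cyclised by umpolung allylation (Pd(PPh3)4 cat, InI, THF/H2O, high dilution: π-allylpalladium to allylindium, addition to C8, lactonisation on O6).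

**Further compounds**
F1 | step 12 | methyl (2E,4R,5Z)-8-[(2R,3S)-3-(acetoxymethyl)-3-(2-hydroxyethyl)oxiran-2-yl]-4-hydroxy-6-methyl-2-[(4,4,5,5-tetramethyl-1,3,2-dioxaborolan-2-yl)methyl]octa-2,5-dienoate | OCC[C@@]1(COC(C)=O)O[C@@H]1CC/C(C)=C\[C@@H](O)/C=C(\CB1OC(C)(C)C(C)(C)O1)C(=O)OC
F2 | step 12 | methyl (2E,4R,5Z)-8-[(2R,3S)-3-(acetoxymethyl)-3-(2-oxoethyl)oxiran-2-yl]-4-hydroxy-6-methyl-2-[(4,4,5,5-tetramethyl-1,3,2-dioxaborolan-2-yl)methyl]octa-2,5-dienoate | O=CC[C@@]1(COC(C)=O)O[C@@H]1CC/C(C)=C\[C@@H](O)/C=C(\CB1OC(C)(C)C(C)(C)O1)C(=O)OC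
F3 | step 4 | methyl 2-[bis(2,2,2-trifluoroethoxy)phosphoryl]-4-[(tert-butyldimethylsilyl)oxy]butanoate | COC(=O)C(CCO[Si](C)(C)C(C)(C)C)P(=O)(OCC(F)(F)F)OCC(F)(F)F
F4 | step 4 | methyl (2Z,6Z)-8-[(tert-butyldimethylsilyl)oxy]-2-{2-[(tert-butyldimethylsilyl)oxy]ethyl}-6-methylocta-2,6-dienoate | COC(=O)/C(CCO[Si](C)(C)C(C)(C)C)=C\CC/C(C)=C\CO[Si](C)(C)C(C)(C)C
F5 | step 11 | methyl (2E,4R,5Z)-8-[(2R,3S)-3-(acetoxymethyl)-3-(2-oxoethyl)oxiran-2-yl]-2-{[(2,2-dimethylpropanoyl)oxy]methyl}-4-hydroxy-6-methylocta-2,5-dienoate | O=CC[C@@]1(COC(C)=O)O[C@@H]1CC/C(C)=C\[C@@H](O)/C=C(\COC(=O)C(C)(C)C)C(=O)OC
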